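Assumption: the SMILES is read literally as (2R,3S) (2,3-trans) in the ring, (1R) at the side-chain carbinol and (E) (tiglate) for both esters; the L-fructose-derived enantiomer of the Shi ketone is taken as purchasable.

## Retrosynthetic overview

1. Target ⇐ bis-tiglate by late allylic C–H oxidation of the isopropenyl CH3; bis-tiglate ⇐ diol + 2 tigloyl chloride; diol ⇐ aryl methyl ketone (ent-toxol) by asymmetric transfer hydrogenation, which sets the (1R) carbinol.
2. The only ring to be made is the dihydrofuran. Its O1–C2 bond is closed as in tremetone/toxol biogenesis, by attack of the phenol oxygen on an epoxidised C5 side chain. Here the epoxide sits on the styrenyl C3=C2 bond of a 3-methylbuta-1,3-dienyl (dehydroprenyl) chain, so one anti 5-endo opening at the allylic carbon gives C2, C3, the trans relation, the free C3–OH and the intact isopropenyl group at once.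
3. Vinyl epoxide ⇐ (E)-dienyl aryl silyl ether by Shi epoxidation (source of both ring stereocentres); diene ⇐ 3-bromo-4-hydroxyacetophenone + dienylboronate (from 2-methylbut-1-en-3-yne and pinacolborane) by one-pot hydroboration/Suzuki coupling.
4. Ring order: benzene ring bought → oxirane (step 3) → dihydrofuran (step 4).

## Route

Step 1
Reactants: 1 2-methylbut-1-en-3-yne; 2 pinacolborane; 3 1-(3-bromo-4-hydroxyphenyl)ethan-1-one
Product: 5 1-{4-hydroxy-3-[(1E)-3-methylbuta-1,3-dien-1-yl]phenyl}ethan-1-one, via dienylboronate 4 (not isolated)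
Conditions: 1 (1.3 equiv), 2 (1.15 equiv), Cp2Zr(H)Cl (5 mol %), Et3N (10 mol %), THF, sealed, 50 °C; then 3 (1.0 equiv), Pd(dppf)Cl2 (3 mol %), K2CO3 (3.5 equiv), dioxane/H2O 4:1, 80 °C
Reagents that add atoms: none
Why: Zr-catalysed syn hydroboration of the terminal alkyne (much faster than the 1,1-disubstituted alkene) gives the (E)-dienyl-Bpin, and Suzuki–Miyaura coupling with the aryl bromide (free phenol tolerated as phenoxide, ketone inert) keeps the E geometry; no stereocentre is formed.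

Step 2
Reactants: 5 1-{4-hydroxy-3-[(1E)-3-methylbuta-1,3-dien-1-yl]phenyl}ethan-1-one
Product: 6 1-{4-[(tert-butyldimethylsilyl)oxy]-3-[(1E)-3-methylbuta-1,3-dien-1-yl]phenyl}ethan-1-one
Conditions: TBSCl (1.2 equiv), imidazole (2.5 equiv), DMF, 0 °C → rt
Reagents that add atoms: tert-butyldimethylsilyl chloride (TBSCl), CC(C)(C)[Si](C)(C)Cl
Why: Standard imidazole-promoted O-silylation of the phenol, which masks the oxidisable phenoxide during the Oxone step and stores it as a fluoride-releasable nucleophile; no stereocentre is formed.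

Step 3
Reactants: 6 1-{4-[(tert-butyldimethylsilyl)oxy]-3-[(1E)-3-methylbuta-1,3-dien-1-yl]phenyl}ethan-1-one
Product: 7 1-{4-[(tert-butyldimethylsilyl)oxy]-3-[(2S,3S)-3-(prop-1-en-2-yl)oxiran-2-yl]phenyl}ethan-1-one
Conditions: ent-Shi ketone (L-fructose-derived, 30 mol %), Oxone (1.4 equiv), K2CO3 (5.8 equiv), Bu4NHSO4 (5 mol %), MeCN/DMM 1:2, aq Na2B4O7–EDTA buffer (pH 10.5), −10 → 0 °C; extract, use crude (no silica)
Reagents that add atoms: Oxone (potassium peroxymonosulfate), [K+].[O-]S(=O)(=O)OO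
Why: Shi asymmetric epoxidation: the chiral dioxirane attacks trans-1,2-disubstituted olefins through a spiro transition state and discriminates against 1,1-disubstituted terminal olefins, so the styrenyl C=C of the diene should be epoxidised (regioselective monoepoxidation of conjugated dienes is a known use of this catalyst), and the L-fructose-derived ketone gives the (2S,3S)-trans epoxide (the D-fructose ketone gives (R,R) with trans-β-methylstyrene), which sets both future ring stereocentres.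

Step 4
Reactants: 7 1-{4-[(tert-butyldimethylsilyl)oxy]-3-[(2S,3S)-3-(prop-1-en-2-yl)oxiran-2-yl]phenyl}ethan-1-one
Product: 9 1-[(2R,3S)-3-hydroxy-2-(prop-1-en-2-yl)-2,3-dihydro-1-benzofuran-5-yl]ethan-1-one, via ammonium phenoxide 8 (not isolated)
Conditions: TBAF (1.1 equiv), THF, −20 °C → rt; H2O work-up
Reagents that add atoms: none
Why: Proposed new method: fluoride desilylation gives the tetrabutylammonium phenoxide 8, whose oxygen attacks the allylic epoxide carbon C2 anti to its C–O bond (5-endo-tet SN2, geometrically strained but made feasible by the loose allylic transition state), so C2 is inverted to R while C3 keeps its S configuration and the 2,3-trans alcohol forms with the isopropenyl group intact; the closest known reactions are the base-induced cyclisation of (E)-2-hydroxystilbene oxides to trans-2-aryl-2,3-dihydrobenzofuran-3-ols and the 5-endo opening of vinyl epoxides by hydroxyl groups.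

Step 5
Reactants: 9 1-[(2R,3S)-3-hydroxy-2-(prop-1-en-2-yl)-2,3-dihydro-1-benzofuran-5-yl]ethan-1-one
Product: 10 (2R,3S)-5-[(1R)-1-hydroxyethyl]-2-(prop-1-en-2-yl)-2,3-dihydro-1-benzofuran-3-ol
Conditions: RuCl(p-cymene)[(R,R)-TsDPEN] (1 mol %), HCO2H/Et3N (5:2), EtOAc, 30 °C
Reagents that add atoms: none
Why: Noyori–Ikariya asymmetric transfer hydrogenation reduces only the aryl methyl ketone (isopropenyl group, benzylic C–O bonds and free OH are untouched), and the (R,R)-TsDPEN catalyst gives (R)-1-arylethanols under catalyst control, which sets the side-chain stereocentre.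

Step 6
Reactants: 10 (2R,3S)-5-[(1R)-1-hydroxyethyl]-2-(prop-1-en-2-yl)-2,3-dihydro-1-benzofuran-3-ol; 11 (2E)-2-methylbut-2-enoyl chloride (tigloyl chloride)
Product: 12 (2R,3S)-5-[(1R)-1-{[(2E)-2-methylbut-2-enoyl]oxy}ethyl]-2-(prop-1-en-2-yl)-2,3-dihydro-1-benzofuran-3-yl (2E)-2-methylbut-2-enoate
Conditions: 11 (2.6 equiv), pyridine (6 equiv), DMAP (0.2 equiv), CH2Cl2, 0 °C → rt
Reagents that add atoms: none
Why: DMAP-catalysed acylation of both secondary benzylic alcohols with retention at carbon; the (E)-tiglate is the thermodynamically stable geometry, and pyridine rather than a trialkylamine avoids vinylketene-mediated deconjugation.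

Step 7
Reactants: 12 (2R,3S)-5-[(1R)-1-{[(2E)-2-methylbut-2-enoyl]oxy}ethyl]-2-(prop-1-en-2-yl)-2,3-dihydro-1-benzofuran-3-yl (2E)-2-methylbut-2-enoate
Product: 14 (2R,3S)-5-[(1R)-1-{[(2E)-2-methylbut-2-enoyl]oxy}ethyl]-2-(3-oxoprop-1-en-2-yl)-2,3-dihydro-1-benzofuran-3-yl (2E)-2-methylbut-2-enoate, via allylic alcohol 13 (not isolated)
Conditions: SeO2 (2.0 equiv), 1,4-dioxane, 80 °C
Reagents that add atoms: selenium dioxide, O=[Se]=O
Why: Riley allylic oxidation: ene reaction of SeO2 at the electron-rich 1,1-disubstituted alkene with loss of a methyl hydrogen (CH3 preferred over the methine C2–H; the electron-poor tiglate olefins react far more slowly) and [2,3]-sigmatropic shift give allylic alcohol 13, which SeO2 oxidises on to the 2-substituted acrolein in the same flask; no stereocentre is touched.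

## Compound list

1 | 2-methylbut-1-en-3-yne | C=C(C)C#C | starting material
2 | pinacolborane (4,4,5,5-tetramethyl-1,3,2-dioxaborolane) | CC1(C)OBOC1(C)C | starting material
3 | 1-(3-bromo-4-hydroxyphenyl)ethan-1-one | CC(=O)c1ccc(O)c(Br)c1 | starting material
4 | 4,4,5,5-tetramethyl-2-[(1E)-3-methylbuta-1,3-dien-1-yl]-1,3,2-dioxaborolane | C=C(C)/C=C/B1OC(C)(C)C(C)(C)O1 | intermediate
5 | 1-{4-hydroxy-3-[(1E)-3-methylbuta-1,3-dien-1-yl]phenyl}ethan-1-one | CC(=O)c1ccc(O)c(/C=C/C(C)=C)c1 | intermediate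
6 | 1-{4-[(tert-butyldimethylsilyl)oxy]-3-[(1E)-3-methylbuta-1,3-dien-1-yl]phenyl}ethan-1-one | CC(=O)c1ccc(O[Si](C)(C)C(C)(C)C)c(/C=C/C(C)=C)c1 | intermediate
7 | 1-{4-[(tert-butyldimethylsilyl)oxy]-3-[(2S,3S)-3-(prop-1-en-2-yl)oxiran-2-yl]phenyl}ethan-1-one | CC(=O)c1ccc(O[Si](C)(C)C(C)(C)C)c([C@@H]2O[C@H]2C(C)=C)c1 | intermediate
8 | tetrabutylammonium 4-acetyl-2-[(2S,3S)-3-(prop-1-en-2-yl)oxiran-2-yl]phenolate | CC(=O)c1ccc([O-])c([C@@H]2O[C@H]2C(C)=C)c1.CCCC[N+](CCCC)(CCCC)CCCC | intermediate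
9 | 1-[(2R,3S)-3-hydroxy-2-(prop-1-en-2-yl)-2,3-dihydro-1-benzofuran-5-yl]ethan-1-one (ent-toxol) | C=C(C)[C@H]1Oc2ccc(C(C)=O)cc2[C@@H]1O | intermediate
10 | (2R,3S)-5-[(1R)-1-hydroxyethyl]-2-(prop-1-en-2-yl)-2,3-dihydro-1-benzofuran-3-ol | C=C(C)[C@H]1Oc2ccc([C@@H](C)O)cc2[C@@H]1O | intermediate
11 | (2E)-2-methylbut-2-enoyl chloride (tigloyl chloride) | C/C=C(\C)C(Cl)=O | starting material
12 | (2R,3S)-5-[(1R)-1-{[(2E)-2-methylbut-2-enoyl]oxy}ethyl]-2-(prop-1-en-2-yl)-2,3-dihydro-1-benzofuran-3-yl (2E)-2-methylbut-2-enoate | C=C(C)[C@H]1Oc2ccc([C@@H](C)OC(=O)/C(C)=C/C)cc2[C@@H]1OC(=O)/C(C)=C/C | intermediate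
13 | (2R,3S)-2-(3-hydroxyprop-1-en-2-yl)-5-[(1R)-1-{[(2E)-2-methylbut-2-enoyl]oxy}ethyl]-2,3-dihydro-1-benzofuran-3-yl (2E)-2-methylbut-2-enoate | C=C(CO)[C@H]1Oc2ccc([C@@H](C)OC(=O)/C(C)=C/C)cc2[C@@H]1OC(=O)/C(C)=C/C | intermediate
14 | (2R,3S)-5-[(1R)-1-{[(2E)-2-methylbut-2-enoyl]oxy}ethyl]-2-(3-oxoprop-1-en-2-yl)-2,3-dihydro-1-benzofuran-3-yl (2E)-2-methylbut-2-enoate | C=C(C=O)[C@H]1Oc2ccc([C@@H](C)OC(=O)/C(C)=C/C)cc2[C@@H]1OC(=O)/C(C)=C/C | target

## Step count and risks

Total step count: 7. Longest linear sequence: 7.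

**Step 3 (Shi epoxidation of the diene).** Risk: the isopropenyl C=C may compete (regioisomeric epoxide or bis-epoxide), or the ee may be moderate. The fallback sets out from 3 and comes back at 7. Heck coupling of 3 with 2-methylbut-3-en-2-ol (Pd(OAc)2, P(o-tol)3, Et3N, MeCN, 80 °C) gives 1-{4-hydroxy-3-[(1E)-3-hydroxy-3-methylbut-1-en-1-yl]phenyl}ethan-1-one F1, in which the second olefin is stored as a tertiary carbinol. Silylation (TBSCl, imidazole, DMF) gives 1-{4-[(tert-butyldimethylsilyl)oxy]-3-[(1E)-3-hydroxy-3-methylbut-1-en-1-yl]phenyl}ethan-1-one F2. The same ent-Shi epoxidation, now on a substrate with a single olefin, gives 1-{4-[(tert-butyldimethylsilyl)oxy]-3-[(2S,3R)-3-(2-hydroxypropan-2-yl)oxiran-2-yl]phenyl}ethan-1-one F3 (same face as in 7; the second descriptor changes only through CIP priority). Burgess dehydration (benzene, 50 °C), in which only methyl hydrogens can be lost without forming an alkylidene oxirane, unveils the isopropenyl group and gives 7.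

**Step 4 (5-endo epoxide opening).** Risk: the phenoxide may instead open the benzylic C3–O bond to an o-quinone methide (followed by 1,5-H shift to a benzyl ketone), or C2 may close partly cis. The fallback sets out from 7 and comes back at 9. Buffered desilylation (TBAF/AcOH 1:1, THF, −40 °C) gives the free phenol 1-{4-hydroxy-3-[(2S,3S)-3-(prop-1-en-2-yl)oxiran-2-yl]phenyl}ethan-1-one F4, used at once. Pd(PPh3)4 (5 mol %, THF, 0 °C → rt) then ionises only the allylic C2–O bond (Tsuji–Trost), and the phenol closes the five-membered ring on the π-allyl terminus under neutral conditions. The 2-methylallyl-Pd faces interconvert (η3–η1–η3 at the CH2 terminus) and the aryl allyl ether can re-ionise, so the more stable 2,3-trans isomer 9 is expected under thermodynamic control, with C3 untouched.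

**Step 7 (SeO2 oxidation).** Risk: stalling at alcohol 13, over-oxidation, or acid-promoted loss of tiglic acid from C3 (aromatisation to the benzofuran) at 80 °C. The fallback sets out from 12 and comes back at 14. Ene-type allylic chlorination (Ca(OCl)2, solid CO2, CH2Cl2/H2O, 0 °C) gives (2R,3S)-2-(3-chloroprop-1-en-2-yl)-5-[(1R)-1-{[(2E)-2-methylbut-2-enoyl]oxy}ethyl]-2,3-dihydro-1-benzofuran-3-yl (2E)-2-methylbut-2-enoate F5. N-Oxide oxidation of the allylic chloride (N-methylmorpholine N-oxide, cat. NaI, MeCN, rt) then gives aldehyde 14 under near-neutral conditions.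

## Further compounds

F1 | step 3 | 1-{4-hydroxy-3-[(1E)-3-hydroxy-3-methylbut-1-en-1-yl]phenyl}ethan-1-one | CC(=O)c1ccc(O)c(/C=C/C(C)(C)O)c1
F2 | step 3 | 1-{4-[(tert-butyldimethylsilyl)oxy]-3-[(1E)-3-hydroxy-3-methylbut-1-en-1-yl]phenyl}ethan-1-one | CC(=O)c1ccc(O[Si](C)(C)C(C)(C)C)c(/C=C/C(C)(C)O)c1
F3 | step 3 | 1-{4-[(tert-butyldimethylsilyl)oxy]-3-[(2S,3R)-3-(2-hydroxypropan-2-yl)oxiran-2-yl]phenyl}ethan-1-one | CC(=O)c1ccc(O[Si](C)(C)C(C)(C)C)c([C@@H]2O[C@H]2C(C)(C)O)c1
F4 | step 4 | 1-{4-hydroxy-3-[(2S,3S)-3-(prop-1-en-2-yl)oxiran-2-yl]phenyl}ethan-1-one | CC(=O)c1ccc(O)c([C@@H]2O[C@H]2C(C)=C)c1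
F5 | step 7 | (2R,3S)-2-(3-chloroprop-1-en-2-yl)-5-[(1R)-1-{[(2E)-2-methylbut-2-enoyl]oxy}ethyl]-2,3-dihydro-1-benzofuran-3-yl (2E)-2-methylbut-2-enoate | C=C(CCl)[C@H]1Oc2ccc([C@@H](C)OC(=O)/C(C)=C/C)cc2[C@@H]1OC(=O)/C(C)=C/C
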